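**Numbering used.** Target: C1(=O)–O2–C3(Ar1)–C3a–C4H2–O5–C6(Ar2)–C6a; ring A is the lactone, ring B the tetrahydrofuran; Ar1 is the 3,4,5-trioxygenated aryl, Ar2 the 3,4-dioxygenated aryl. Compounds 1–17 are defined in the steps and the compound list.

## Analysis of the target

Compound 17 is a cis-fused bicycle in which γ-lactone ring A (C1, O2, C3, C3a, C6a) shares the C3a–C6a bond with tetrahydrofuran ring B (C3a, C4, O5, C6, C6a). C3 carries the 3,4,5-trihydroxyphenyl group and C6 the 3,4-dihydroxyphenyl group. The four stereocentres C3, C3a, C6a and C6 are contiguous, (3S,3aR,6S,6aS): the bridgehead hydrogens are cis, and each aryl group lies on the convex face (H3/H3a trans, H6/H6a trans). The sensitive parts are the catechol and pyrogallol rings (air oxidation), the two benzylic C–O bonds at C3 and C6, each para to an oxygen and so prone to ionisation, epimerisation and hydrogenolysis, and C6a next to the lactone carbonyl. The synthesis is hard because nothing in the molecule is symmetrical: one ring is a lactone and the other an ether, the aryl groups differ, and C3 and C6 must be set independently at opposite ends of the bicycle. The strategy rests on C6 of ring B: it is a benzylic carbon with a strongly cation-stabilising aryl group and stands 1,3 to C4 through C3a. With C4 as an aldehyde, O5–C6 is the bond that forms when a cyclopropane C3a–C6–C6a, fused to ring A and carrying the formyl group on C3a, ionises at C3a–C6. Such a lactone-fused cyclopropane is the product of an intramolecular carbene addition of an allylic diazoacetate, so the skeleton reduces to one alkyne, one aldehyde and a diazoacetyl unit.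

## Retrosynthetic reasoning

**17 from 16.** The five phenolic O–H bonds are traced back to benzyl ethers. The phenols must stay masked through every metal-catalysed and oxidative step. Benzyl is chosen because it tolerates nickel, rhodium, fluoride, Lewis acid and silane/acid, and is removed without acid or base. The forward step has to cleave five aryl O–CH2Ph bonds and spare the benzylic C3–O2 and C6–O5 bonds.

**16 from 15.** The hydrogens on C3a and C4 are removed, giving the enol ether C3a=C4–O5. This takes the C3a stereocentre off the list: the forward reduction sets it from C6a, because only the cis-fused bicycle is unstrained. The forward step must deliver a proton to C3a on the face of H6a and a hydride to C4 without ionising C3–O2.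

**15 from 14 (key disconnection).** O5–C6 is cut and C3a–C6 is joined, so ring B becomes a cyclopropane plus a formyl group on C3a. This is the one bond of ring B whose carbon end can be a stabilised benzylic cation and whose oxygen end can be an enolate oxygen. The gain is that ring B, the O5–C6 bond and the C6 stereocentre arise by isomerisation, with no reagent incorporated, and that C6 is already bonded to C6a, so regiochemistry is fixed by connectivity. The forward step must cleave C3a–C6 and not C6a–C6, close with Ar2 trans to C1, and leave C3 and C6a alone.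

**14 from 13 from 12.** The formyl group is traced to a primary alcohol and then to its silyl ether, because a free aldehyde would not survive the nickel coupling or the carbenoid. Two routine steps unmask it just before it is needed.

**12 from 11.** The two cyclopropane bonds at C6a (C6a–C3a and C6a–C6) are cut, giving a carbene on the carbon next to the lactone carbonyl and an alkene C3a=C6. The ester tether is ring A itself, so no tether atom is wasted. The addition is stereospecific, so an E alkene puts Ar2 exo, cis to the CH2OSi group. What is not automatic is the alkene face relative to C3. In the transition state that places Ar1 exo, as 14 requires, Ar1 eclipses the CH2OSi group on C3a (allylic 1,2-strain), so an achiral catalyst is expected to favour the other face. The forward step therefore uses a chiral dirhodium carboxamidate whose own face preference is the required one.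

**11 from 8 from 6 and 7.** The diazoacetate is cut at the ester C–O bond and at the diazo group. Acylation with 7 and exchange of bromide for N2 through a sulfonylhydrazine reagent are mild enough for a benzylic, allylic ester.

**6 from 3 and 4.** The C3–C3a bond and the vinylic C6–H bond are cut: a reductive coupling of alkyne 3 with aldehyde 4. One step sets the C3 stereocentre, the regiochemistry (C–C bond at the alkyne carbon remote from Ar2) and the E geometry (syn addition of H and C).

**3 from 1 and 2.** The aryl–alkynyl bond is cut; a cross-coupling of aryl bromide 1 with the terminal alkyne 2.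

## Alternatives that were turned down

**Alternative 1:** Both rings are disconnected at once, C6a–C3a and C3–O2, back to the acyclic malonate ether A2. In the forward step Mn(OAc)3 (trivalent manganese) oxidises the malonate to a radical at C6a, which cyclises 5-exo onto the cinnamyl alkene. Cu(OAc)2 (divalent copper) oxidises the benzylic radical at C3 to a cation, and an ester oxygen captures it with loss of a tert-butyl group, giving A1.
- For: two rings, one C–C bond, one C–O bond and three stereocentres in one step, and A2 is about two steps from an aldehyde, a malonate and a cinnamyl alcohol. On step count and bond economy this is stronger than the chosen route.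
- Against: the only stereocentre of A2 is a β-alkoxy malonate carbon made by a reversible oxa-Michael addition, so there is no secure handle on absolute configuration. One-electron oxidants in hot acetic acid meet five electron-rich benzyl aryl ethers and an oxidisable benzylic ether C–H at C6. C3 is set in an uncontrolled cation capture. The extra ester on C6a must then be removed by acidolysis and decarboxylation next to two acid-labile benzylic C–O bonds.
- The chosen strategy spends about three more steps and gains a catalytic asymmetric entry and closed-shell steps in which each stereocentre has a named control element.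

**Alternative 2:** C3a–C6a is disconnected by a retro-[3,3] shift to the nine-membered allylic lactone A4. In the forward step the silyl ketene acetal of A4 undergoes Ireland–Claisen rearrangement, contracting the ring to the tetrahydrofuran acid A3 with cis carboxyl and 1-arylvinyl groups.
- For: the C3a–C6a bond and its cis relationship come from a pericyclic step with predictable transfer of chirality from C6.
- Against: A4 is a medium-ring lactone with a Z-trisubstituted alkene, costly to close. Its enolate has the ring oxygen O5 in the β-position and can fragment by β-elimination. In A3, C3 is an sp2 carbon with one carbon too many, so the alkene must be cleaved to the aryl ketone in the presence of electron-rich arenes, reduced and lactonised, and hydride attack from the convex face would place Ar1 on the concave side.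
- The chosen strategy is shorter after the key step (two steps instead of four or five) and sets C3 first, by catalyst control.

**Alternative 3:** Ring B is disconnected at C6–C6a and C4–C3a into the butenolide A6 and a carbonyl ylide. In the forward step CsF releases the ylide from the α-chloro silylmethyl ether A7, and it adds across the butenolide double bond anti to Ar1, giving A5, which is the same compound as 16.
- For: this is the most convergent plan. Both C–C bonds of ring B and three stereocentres form in one step at the final oxidation level, and face selection anti to the γ-aryl group is reliable. It is clearly stronger than the chosen route on step count.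
- Against: the ylide is unsymmetrical, and nothing forces its benzylic end to C6a and its CH2 end to C3a; the regioisomer is a constitutional isomer of A5. The orientation of Ar2 relative to the lactone carbonyl is uncontrolled. A6 has an acidic γ-hydrogen (benzylic, vinylogous to the carbonyl) and can racemise under basic fluoride. A7 is a hydrolytically labile α-chloro ether of an electron-rich aldehyde.
- The chosen strategy offers regiochemistry fixed by connectivity (C6 is bonded to C6a from the cyclopropanation onwards) and a stereocontrol element for C6.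

Key step: step 8

**Assumption 1:** (+)-neomenthyldiphenylphosphine is taken to give the 1R alcohol 6 in step 2; if the first run shows the opposite sense, the (−)-ligand is used and nothing else changes.

**Assumption 2:** The route is written for the enantiomer of Rh2(MPPIM)4, dirhodium tetrakis[methyl 2-oxo-1-(3-phenylpropanoyl)imidazolidine-4-carboxylate], that selects the alkene face anti to Ar1 in 11.

## Route

Step 1
Reactants: 1 4-bromo-1,2-bis(benzyloxy)benzene; 2 tert-butyldimethyl(prop-2-yn-1-yloxy)silane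
Product: 3 tert-butyl({3-[3,4-bis(benzyloxy)phenyl]prop-2-yn-1-yl}oxy)dimethylsilane
Conditions: PdCl2(PPh3)2 (3 mol %), CuI (6 mol %), Et3N/DMF 1:1, 80 °C
Reagents that add atoms: none
Why: Sonogashira coupling of an aryl bromide with a terminal alkyne; the electron-rich bromide needs heat for oxidative addition, and the silyl and benzyl ethers are inert to the amine and to the palladium/copper pair.

Step 2
Reactants: 3 tert-butyl({3-[3,4-bis(benzyloxy)phenyl]prop-2-yn-1-yl}oxy)dimethylsilane; 4 3,4,5-tris(benzyloxy)benzaldehyde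
Product: 6 (1R,2E)-3-[3,4-bis(benzyloxy)phenyl]-2-({[tert-butyl(dimethyl)silyl]oxy}methyl)-1-[3,4,5-tris(benzyloxy)phenyl]prop-2-en-1-ol, via O-diethylboryl ether 5 (not isolated)
Conditions: Ni(cod)2 (10 mol %), (+)-neomenthyldiphenylphosphine (20 mol %), Et3B (2 equiv), EtOAc/1,3-dimethylimidazolidin-2-one 1:1, 0 °C to rt; aq NH4Cl
Reagents that add atoms: none
Why: Nickel-catalysed reductive coupling of an alkyne and an aldehyde: oxidative cyclisation on zerovalent nickel joins the aldehyde carbon to the alkyne carbon remote from the aryl group, and ethyl transfer from boron, β-hydride elimination and C–H reductive elimination deliver hydrogen syn to the new C–C bond, which fixes the E geometry (Ar2 cis to CH2OSi). The chiral monophosphine differentiates the aldehyde faces and sets the carbinol centre, C3 of the target, as R in 6.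

Step 3
Reactants: 6 (1R,2E)-3-[3,4-bis(benzyloxy)phenyl]-2-({[tert-butyl(dimethyl)silyl]oxy}methyl)-1-[3,4,5-tris(benzyloxy)phenyl]prop-2-en-1-ol; 7 bromoacetyl bromide
Product: 8 (1R,2E)-3-[3,4-bis(benzyloxy)phenyl]-2-({[tert-butyl(dimethyl)silyl]oxy}methyl)-1-[3,4,5-tris(benzyloxy)phenyl]prop-2-en-1-yl bromoacetate
Conditions: NaHCO3 (3 equiv), MeCN/CH2Cl2, 0 °C
Reagents that add atoms: none
Why: Acylation of the secondary alcohol at the acyl bromide carbon, which is far faster than substitution at CH2Br; the insoluble mild base and low temperature keep the benzylic, allylic ester from ionising.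

Step 4
Reactants: 8 (1R,2E)-3-[3,4-bis(benzyloxy)phenyl]-2-({[tert-butyl(dimethyl)silyl]oxy}methyl)-1-[3,4,5-tris(benzyloxy)phenyl]prop-2-en-1-yl bromoacetate
Product: 11 (1R,2E)-3-[3,4-bis(benzyloxy)phenyl]-2-({[tert-butyl(dimethyl)silyl]oxy}methyl)-1-[3,4,5-tris(benzyloxy)phenyl]prop-2-en-1-yl diazoacetate, via ditosylhydrazinoacetate 9 (not isolated), via glyoxylate tosylhydrazone 10 (not isolated)
Conditions: TsNHNHTs (2 equiv), DBU (5 equiv), THF, 0 °C
Reagents that add atoms: 1,2-bis(4-methylbenzenesulfonyl)hydrazine, Cc1ccc(cc1)S(=O)(=O)NNS(=O)(=O)c1ccc(C)cc1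
Why: N-Alkylation of the ditosylhydrazine anion by the bromoacetate, then two base-induced losses of sulfinate (the second a Bamford–Stevens-type elimination), give the diazoacetate at 0 °C without touching the stereocentre.

Step 5
Reactants: 11 (1R,2E)-3-[3,4-bis(benzyloxy)phenyl]-2-({[tert-butyl(dimethyl)silyl]oxy}methyl)-1-[3,4,5-tris(benzyloxy)phenyl]prop-2-en-1-yl diazoacetate
Product: 12 (1R,4R,5S,6S)-6-[3,4-bis(benzyloxy)phenyl]-5-({[tert-butyl(dimethyl)silyl]oxy}methyl)-4-[3,4,5-tris(benzyloxy)phenyl]-3-oxabicyclo[3.1.0]hexan-2-one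
Conditions: Rh2(MPPIM)4 (1 mol %, enantiomer giving 12), CH2Cl2, reflux, 11 added over 10 h
Reagents that add atoms: none
Why: Intramolecular cyclopropanation of an allylic diazoacetate by a dirhodium carboxamidate carbenoid: the concerted addition keeps the E geometry (Ar2 exo, cis to CH2OSi) and the five-membered tether forces the cis ring fusion. The alkene face, and with it C6a and C3a relative to C3, is imposed by the catalyst enantiomer whose preferred face is the one anti to Ar1; an achiral catalyst is avoided because allylic 1,2-strain between Ar1 and CH2OSi disfavours that face in the substrate itself.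

Step 6
Reactants: 12 (1R,4R,5S,6S)-6-[3,4-bis(benzyloxy)phenyl]-5-({[tert-butyl(dimethyl)silyl]oxy}methyl)-4-[3,4,5-tris(benzyloxy)phenyl]-3-oxabicyclo[3.1.0]hexan-2-one
Product: 13 (1R,4R,5S,6S)-6-[3,4-bis(benzyloxy)phenyl]-5-(hydroxymethyl)-4-[3,4,5-tris(benzyloxy)phenyl]-3-oxabicyclo[3.1.0]hexan-2-one
Conditions: HF·pyridine, pyridine/THF, 0 °C to rt
Reagents that add atoms: none
Why: Fluoride cleavage of the primary silyl ether; buffered HF·pyridine is neither basic enough to open the lactone nor acidic enough to ionise the aryl cyclopropane. The freed CH2OH is trans to the lactone carbonyl across the ring fusion, so it cannot translactonise.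

Step 7
Reactants: 13 (1R,4R,5S,6S)-6-[3,4-bis(benzyloxy)phenyl]-5-(hydroxymethyl)-4-[3,4,5-tris(benzyloxy)phenyl]-3-oxabicyclo[3.1.0]hexan-2-one
Product: 14 (1R,4R,5R,6S)-6-[3,4-bis(benzyloxy)phenyl]-2-oxo-4-[3,4,5-tris(benzyloxy)phenyl]-3-oxabicyclo[3.1.0]hexane-5-carbaldehyde
Conditions: Dess–Martin periodinane (1.5 equiv), NaHCO3, CH2Cl2, 0 °C to rt
Reagents that add atoms: none
Why: Dess–Martin oxidation of a neopentyl-type primary alcohol under buffered, near-neutral conditions; the aldehyde has no α-hydrogen, so it can neither epimerise nor enolise. It is used at once, because it is the activated donor–acceptor cyclopropane of the next step.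

Step 8
Reactants: 14 (1R,4R,5R,6S)-6-[3,4-bis(benzyloxy)phenyl]-2-oxo-4-[3,4,5-tris(benzyloxy)phenyl]-3-oxabicyclo[3.1.0]hexane-5-carbaldehyde
Product: 15 (3R,6S,6aS)-6-[3,4-bis(benzyloxy)phenyl]-3-[3,4,5-tris(benzyloxy)phenyl]-6,6a-dihydro-1H,3H-furo[3,4-c]furan-1-one
Conditions: Sc(OTf)3 (5 mol %), 4 Å molecular sieves, CH2Cl2, −40 to 0 °C; Et3N quench
Reagents that add atoms: none
Why: Sc(OTf)3 binds the formyl oxygen of 14, and the C3a–C6 bond, flanked by the Ar2 donor on C6 and the formyl acceptor on C3a, heterolyses to a 3,4-dialkoxybenzylic cation at C6 and a scandium enolate C3a=C4–O. The enolate oxygen then bonds to C6, which makes O5–C6 and turns the three-membered ring into ring B in its 2,3-dihydrofuran form; the closest known reaction type is the Lewis-acid-catalysed Cloke–Wilson rearrangement of donor–acceptor cyclopropyl ketones and aldehydes. Ring B closes 5-exo-trig: the oxygen attacks the cationic carbon, whose π bond to the arene lies outside the new ring. The new stereocentre C6 is controlled by C6a: in the cation the C6a–H bond lies in the plane of the benzylic cation to avoid allylic 1,3-strain with the aryl ring, and O5, held on the C3a side, adds so that Ar2 ends up trans to C1; collapse of a tight ion pair with retention gives the same isomer, because Ar2 is exo in 14. The step needs cleavage of C3a–C6 and not of C6a–C6: the aldehyde enolate is the better leaving carbanion, and the other zwitterion has no ring-forming outlet (its lactone oxygen could only close a strained bicyclic ketene acetal), so it can only return to 14. C3 and C6a take no part, and the formyl group has no α-hydrogen. Low temperature, low catalyst loading and the amine quench are chosen because in 15 the C3–O2 bond has become allylic to the enol ether.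

Step 9
Reactants: 15 (3R,6S,6aS)-6-[3,4-bis(benzyloxy)phenyl]-3-[3,4,5-tris(benzyloxy)phenyl]-6,6a-dihydro-1H,3H-furo[3,4-c]furan-1-one
Product: 16 (3S,3aR,6S,6aS)-6-[3,4-bis(benzyloxy)phenyl]-3-[3,4,5-tris(benzyloxy)phenyl]tetrahydro-1H,3H-furo[3,4-c]furan-1-one
Conditions: Et3SiH (3 equiv), CF3CO2H (5 equiv), CH2Cl2, −78 to −30 °C; NaHCO3 quench
Reagents that add atoms: none
Why: Ionic hydrogenation of an enol ether: protonation at C3a gives the oxocarbenium ion at C4, which takes hydride from the silane and becomes CH2. The proton should add to C3a on the face of H6a, because only that gives the unstrained cis-fused bicycle and the protonation is reversible; this sets C3a.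

Step 10
Reactants: 16 (3S,3aR,6S,6aS)-6-[3,4-bis(benzyloxy)phenyl]-3-[3,4,5-tris(benzyloxy)phenyl]tetrahydro-1H,3H-furo[3,4-c]furan-1-one
Product: 17 (3S,3aR,6S,6aS)-6-(3,4-dihydroxyphenyl)-3-(3,4,5-trihydroxyphenyl)tetrahydro-1H,3H-furo[3,4-c]furan-1-one
Conditions: H2 (1 atm), 10% Pd/C, EtOAc/MeOH 1:1, rt, stopped after uptake of 5 equiv; filtered under argon
Reagents that add atoms: none
Why: Hydrogenolysis of five aryl benzyl ethers on palladium; in neutral medium at 1 atm the aryl O–CH2Ph bonds should cleave well before the secondary benzylic C3–O2 and C6–O5 bonds. The polyphenol is handled under argon.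

## Compound list

1 | 4-bromo-1,2-bis(benzyloxy)benzene | Brc1ccc(OCc2ccccc2)c(OCc2ccccc2)c1 | starting material
2 | tert-butyldimethyl(prop-2-yn-1-yloxy)silane | C#CCO[Si](C)(C)C(C)(C)C | starting material
3 | tert-butyl({3-[3,4-bis(benzyloxy)phenyl]prop-2-yn-1-yl}oxy)dimethylsilane | CC(C)(C)[Si](C)(C)OCC#Cc1ccc(OCc2ccccc2)c(OCc2ccccc2)c1 | intermediate
4 | 3,4,5-tris(benzyloxy)benzaldehyde | O=Cc1cc(OCc2ccccc2)c(OCc2ccccc2)c(OCc2ccccc2)c1 | starting material
5 | (1R,2E)-3-[3,4-bis(benzyloxy)phenyl]-2-({[tert-butyl(dimethyl)silyl]oxy}methyl)-1-[3,4,5-tris(benzyloxy)phenyl]prop-2-en-1-yl diethylborinate (O-diethylboryl ether of 6, not isolated) | CCB(CC)O[C@H](c1cc(OCc2ccccc2)c(OCc2ccccc2)c(OCc2ccccc2)c1)/C(CO[Si](C)(C)C(C)(C)C)=C/c1ccc(OCc2ccccc2)c(OCc2ccccc2)c1 | intermediate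
6 | (1R,2E)-3-[3,4-bis(benzyloxy)phenyl]-2-({[tert-butyl(dimethyl)silyl]oxy}methyl)-1-[3,4,5-tris(benzyloxy)phenyl]prop-2-en-1-ol | O[C@H](c1cc(OCc2ccccc2)c(OCc2ccccc2)c(OCc2ccccc2)c1)/C(CO[Si](C)(C)C(C)(C)C)=C/c1ccc(OCc2ccccc2)c(OCc2ccccc2)c1 | intermediate
7 | bromoacetyl bromide | BrCC(=O)Br | starting material
8 | (1R,2E)-3-[3,4-bis(benzyloxy)phenyl]-2-({[tert-butyl(dimethyl)silyl]oxy}methyl)-1-[3,4,5-tris(benzyloxy)phenyl]prop-2-en-1-yl bromoacetate | BrCC(=O)O[C@H](c1cc(OCc2ccccc2)c(OCc2ccccc2)c(OCc2ccccc2)c1)/C(CO[Si](C)(C)C(C)(C)C)=C/c1ccc(OCc2ccccc2)c(OCc2ccccc2)c1 | intermediate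
9 | (1R,2E)-3-[3,4-bis(benzyloxy)phenyl]-2-({[tert-butyl(dimethyl)silyl]oxy}methyl)-1-[3,4,5-tris(benzyloxy)phenyl]prop-2-en-1-yl [1,2-bis(4-methylbenzenesulfonyl)hydrazinyl]acetate (not isolated) | Cc1ccc(cc1)S(=O)(=O)NN(CC(=O)O[C@H](c1cc(OCc2ccccc2)c(OCc2ccccc2)c(OCc2ccccc2)c1)/C(CO[Si](C)(C)C(C)(C)C)=C/c1ccc(OCc2ccccc2)c(OCc2ccccc2)c1)S(=O)(=O)c1ccc(C)cc1 | intermediate
10 | (1R,2E)-3-[3,4-bis(benzyloxy)phenyl]-2-({[tert-butyl(dimethyl)silyl]oxy}methyl)-1-[3,4,5-tris(benzyloxy)phenyl]prop-2-en-1-yl {[(4-methylbenzenesulfonyl)amino]imino}acetate (glyoxylate tosylhydrazone, not isolated) | Cc1ccc(cc1)S(=O)(=O)NN=CC(=O)O[C@H](c1cc(OCc2ccccc2)c(OCc2ccccc2)c(OCc2ccccc2)c1)/C(CO[Si](C)(C)C(C)(C)C)=C/c1ccc(OCc2ccccc2)c(OCc2ccccc2)c1 | intermediate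
11 | (1R,2E)-3-[3,4-bis(benzyloxy)phenyl]-2-({[tert-butyl(dimethyl)silyl]oxy}methyl)-1-[3,4,5-tris(benzyloxy)phenyl]prop-2-en-1-yl diazoacetate | [N-]=[N+]=CC(=O)O[C@H](c1cc(OCc2ccccc2)c(OCc2ccccc2)c(OCc2ccccc2)c1)/C(CO[Si](C)(C)C(C)(C)C)=C/c1ccc(OCc2ccccc2)c(OCc2ccccc2)c1 | intermediate
12 | (1R,4R,5S,6S)-6-[3,4-bis(benzyloxy)phenyl]-5-({[tert-butyl(dimethyl)silyl]oxy}methyl)-4-[3,4,5-tris(benzyloxy)phenyl]-3-oxabicyclo[3.1.0]hexan-2-one (both aryls exo) | O=C1O[C@H](c2cc(OCc3ccccc3)c(OCc3ccccc3)c(OCc3ccccc3)c2)[C@@]2(CO[Si](C)(C)C(C)(C)C)[C@H](c3ccc(OCc4ccccc4)c(OCc4ccccc4)c3)[C@@H]12 | intermediate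
13 | (1R,4R,5S,6S)-6-[3,4-bis(benzyloxy)phenyl]-5-(hydroxymethyl)-4-[3,4,5-tris(benzyloxy)phenyl]-3-oxabicyclo[3.1.0]hexan-2-one | O=C1O[C@H](c2cc(OCc3ccccc3)c(OCc3ccccc3)c(OCc3ccccc3)c2)[C@@]2(CO)[C@H](c3ccc(OCc4ccccc4)c(OCc4ccccc4)c3)[C@@H]12 | intermediate
14 | (1R,4R,5R,6S)-6-[3,4-bis(benzyloxy)phenyl]-2-oxo-4-[3,4,5-tris(benzyloxy)phenyl]-3-oxabicyclo[3.1.0]hexane-5-carbaldehyde (locants as in 12 and 13; both aryls exo) | O=C1O[C@H](c2cc(OCc3ccccc3)c(OCc3ccccc3)c(OCc3ccccc3)c2)[C@@]2(C=O)[C@H](c3ccc(OCc4ccccc4)c(OCc4ccccc4)c3)[C@@H]12 | intermediate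
15 | (3R,6S,6aS)-6-[3,4-bis(benzyloxy)phenyl]-3-[3,4,5-tris(benzyloxy)phenyl]-6,6a-dihydro-1H,3H-furo[3,4-c]furan-1-one | O=C1O[C@H](c2cc(OCc3ccccc3)c(OCc3ccccc3)c(OCc3ccccc3)c2)C2=CO[C@H](c3ccc(OCc4ccccc4)c(OCc4ccccc4)c3)[C@@H]12 | intermediate
16 | (3S,3aR,6S,6aS)-6-[3,4-bis(benzyloxy)phenyl]-3-[3,4,5-tris(benzyloxy)phenyl]tetrahydro-1H,3H-furo[3,4-c]furan-1-one | O=C1O[C@H](c2cc(OCc3ccccc3)c(OCc3ccccc3)c(OCc3ccccc3)c2)[C@H]2CO[C@H](c3ccc(OCc4ccccc4)c(OCc4ccccc4)c3)[C@@H]12 | intermediate
17 | (3S,3aR,6S,6aS)-6-(3,4-dihydroxyphenyl)-3-(3,4,5-trihydroxyphenyl)tetrahydro-1H,3H-furo[3,4-c]furan-1-one | O=C1O[C@H](c2cc(O)c(O)c(O)c2)[C@H]2CO[C@H](c3ccc(O)c(O)c3)[C@@H]12 | target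

## Step count and least certain steps

Total: 10 steps. Longest linear sequence: 10 steps (1 or 2 to 17); 4 and 7 enter as purchased compounds.

**Step 8 (key step).** The most likely failure is ionisation of the product and not of the substrate. Once ring B has formed, the lactone C3–O2 bond is allylic to the enol ether as well as benzylic, and continued contact with the Lewis acid can ionise it in a Ferrier-type manner, scrambling C3 or moving the carboxylate to C4. A second risk is loss of the C6a proton from the zwitterion before the oxygen closes, which would give an arylidene lactone. Fallback, from 14 to 15: the ring expansion is run without any Lewis acid, by nucleophilic catalysis with DABCO (20 mol %) in DMSO at 80–100 °C. The amine opens C3a–C6 by substitution at C6 and the resulting aldehyde enolate oxygen displaces the amine 5-exo-tet; two inversions amount to retention, which from the exo aryl of 14 is again Ar2 trans to C1, and no cation is formed that could ionise C3–O2. No new compound is made (F0).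

**Step 5.** The catalyst has to impose the alkene face anti to Ar1 against the substrate's own preference, because in that transition state Ar1 eclipses the CH2OSi group. The likely failures are poor facial selectivity and, when cyclopropanation is slowed, hydride transfer from the benzylic, allylic C–H next to the ester oxygen to the carbenoid. Fallback, from 3 and 4, returning at 16: the C3/C6a relationship is made in the sense the substrate prefers and C3 is inverted at the end.
- Step 2 with the antipodal ligand gives, through the O-diethylboryl ether F1, the (1S,2E)-allylic alcohol F2.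
- Steps 3 and 4 give the (1S)-bromoacetate F3 and, through the ditosylhydrazinoacetate F4 and the glyoxylate tosylhydrazone F5, the (1S)-diazoacetate F6.
- With the same catalyst enantiomer, now reinforcing the substrate bias, F6 should give the endo-Ar1 cyclopropane silyl ether F7, whose cyclopropane carbons are configured as in 12.
- Steps 6 to 9 then give the cyclopropyl carbinol F8, the cyclopropane carbaldehyde F9, the 3-epi dihydrofuranone F10 and the 3-epi lactone F11.
- LiOH (THF/H2O, 0 °C) opens F11 to the hydroxy acid F12, which is freed at pH 5 and used at once. Mitsunobu lactonisation (PPh3, diisopropyl azodicarboxylate, THF, 0 °C) closes C3–O2 with inversion at the benzylic carbon and gives 16.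

**Step 9.** Acid can ionise the allylic C3–O2 bond of 15 before C3a is protonated, and the silane would then reduce the cation to a ring-opened acid; prolonged exposure can also cleave the benzylic C–O bonds of 16 reductively. Fallback, from 15 to 16: hydrogen-atom-transfer hydrogenation under neutral conditions, Mn(dpm)3 (tris(2,2,6,6-tetramethylheptane-3,5-dionato)manganese, 10 mol %), PhSiH3, tert-butyl hydroperoxide, i-PrOH, rt. This is a radical hydrogenation of electron-rich alkenes that leaves benzyl ethers alone, and the ring-fusion hydrogen is again expected cis. No new compound is made (F0).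

**Step 2.** Face discrimination of an electron-rich aromatic aldehyde by a monodentate phosphine may be incomplete, and its sense is assumed. Fallback, from 3 and 4, returning at 6: the coupling is run with achiral PBu3 in place of the chiral ligand, giving, through the racemic O-diethylboryl ether F13, the racemic allylic alcohol F14. Sharpless kinetic resolution (Ti(OiPr)4, L-(+)-diisopropyl tartrate, tert-butyl hydroperoxide 0.6 equiv, 4 Å sieves, CH2Cl2, −20 °C) then epoxidises the 1S enantiomer to the anti epoxy alcohol F15 and leaves 6.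

**Step 10.** Hydrogenolysis may go on to the benzylic C3–O2 and C6–O5 bonds once the aryl ethers are cleaved, and the free pyrogallol and catechol oxidise in air. Fallback, from 16 to 17: non-reductive debenzylation with BCl3 and pentamethylbenzene as benzyl-cation scavenger in CH2Cl2 at −78 °C, quenched with MeOH. No new compound is made (F0).

## Further compounds

F0 | step 8 | none | none
F1 | step 5 | (1S,2E)-3-[3,4-bis(benzyloxy)phenyl]-2-({[tert-butyl(dimethyl)silyl]oxy}methyl)-1-[3,4,5-tris(benzyloxy)phenyl]prop-2-en-1-yl diethylborinate | CCB(CC)O[C@@H](c1cc(OCc2ccccc2)c(OCc2ccccc2)c(OCc2ccccc2)c1)/C(CO[Si](C)(C)C(C)(C)C)=C/c1ccc(OCc2ccccc2)c(OCc2ccccc2)c1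
F2 | step 5 | (1S,2E)-3-[3,4-bis(benzyloxy)phenyl]-2-({[tert-butyl(dimethyl)silyl]oxy}methyl)-1-[3,4,5-tris(benzyloxy)phenyl]prop-2-en-1-ol | O[C@@H](c1cc(OCc2ccccc2)c(OCc2ccccc2)c(OCc2ccccc2)c1)/C(CO[Si](C)(C)C(C)(C)C)=C/c1ccc(OCc2ccccc2)c(OCc2ccccc2)c1
F3 | step 5 | (1S,2E)-3-[3,4-bis(benzyloxy)phenyl]-2-({[tert-butyl(dimethyl)silyl]oxy}methyl)-1-[3,4,5-tris(benzyloxy)phenyl]prop-2-en-1-yl bromoacetate | BrCC(=O)O[C@@H](c1cc(OCc2ccccc2)c(OCc2ccccc2)c(OCc2ccccc2)c1)/C(CO[Si](C)(C)C(C)(C)C)=C/c1ccc(OCc2ccccc2)c(OCc2ccccc2)c1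
F4 | step 5 | (1S,2E)-3-[3,4-bis(benzyloxy)phenyl]-2-({[tert-butyl(dimethyl)silyl]oxy}methyl)-1-[3,4,5-tris(benzyloxy)phenyl]prop-2-en-1-yl [1,2-bis(4-methylbenzenesulfonyl)hydrazinyl]acetate | Cc1ccc(cc1)S(=O)(=O)NN(CC(=O)O[C@@H](c1cc(OCc2ccccc2)c(OCc2ccccc2)c(OCc2ccccc2)c1)/C(CO[Si](C)(C)C(C)(C)C)=C/c1ccc(OCc2ccccc2)c(OCc2ccccc2)c1)S(=O)(=O)c1ccc(C)cc1
F5 | step 5 | (1S,2E)-3-[3,4-bis(benzyloxy)phenyl]-2-({[tert-butyl(dimethyl)silyl]oxy}methyl)-1-[3,4,5-tris(benzyloxy)phenyl]prop-2-en-1-yl {[(4-methylbenzenesulfonyl)amino]imino}acetate | Cc1ccc(cc1)S(=O)(=O)NN=CC(=O)O[C@@H](c1cc(OCc2ccccc2)c(OCc2ccccc2)c(OCc2ccccc2)c1)/C(CO[Si](C)(C)C(C)(C)C)=C/c1ccc(OCc2ccccc2)c(OCc2ccccc2)c1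
F6 | step 5 | (1S,2E)-3-[3,4-bis(benzyloxy)phenyl]-2-({[tert-butyl(dimethyl)silyl]oxy}methyl)-1-[3,4,5-tris(benzyloxy)phenyl]prop-2-en-1-yl diazoacetate | [N-]=[N+]=CC(=O)O[C@@H](c1cc(OCc2ccccc2)c(OCc2ccccc2)c(OCc2ccccc2)c1)/C(CO[Si](C)(C)C(C)(C)C)=C/c1ccc(OCc2ccccc2)c(OCc2ccccc2)c1
F7 | step 5 | (1R,4S,5S,6S)-6-[3,4-bis(benzyloxy)phenyl]-5-({[tert-butyl(dimethyl)silyl]oxy}methyl)-4-[3,4,5-tris(benzyloxy)phenyl]-3-oxabicyclo[3.1.0]hexan-2-one | O=C1O[C@@H](c2cc(OCc3ccccc3)c(OCc3ccccc3)c(OCc3ccccc3)c2)[C@@]2(CO[Si](C)(C)C(C)(C)C)[C@H](c3ccc(OCc4ccccc4)c(OCc4ccccc4)c3)[C@@H]12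
F8 | step 5 | (1R,4S,5S,6S)-6-[3,4-bis(benzyloxy)phenyl]-5-(hydroxymethyl)-4-[3,4,5-tris(benzyloxy)phenyl]-3-oxabicyclo[3.1.0]hexan-2-one | O=C1O[C@@H](c2cc(OCc3ccccc3)c(OCc3ccccc3)c(OCc3ccccc3)c2)[C@@]2(CO)[C@H](c3ccc(OCc4ccccc4)c(OCc4ccccc4)c3)[C@@H]12
F9 | step 5 | (1R,4S,5R,6S)-6-[3,4-bis(benzyloxy)phenyl]-2-oxo-4-[3,4,5-tris(benzyloxy)phenyl]-3-oxabicyclo[3.1.0]hexane-5-carbaldehyde | O=C1O[C@@H](c2cc(OCc3ccccc3)c(OCc3ccccc3)c(OCc3ccccc3)c2)[C@@]2(C=O)[C@H](c3ccc(OCc4ccccc4)c(OCc4ccccc4)c3)[C@@H]12
F10 | step 5 | (3S,6S,6aS)-6-[3,4-bis(benzyloxy)phenyl]-3-[3,4,5-tris(benzyloxy)phenyl]-6,6a-dihydro-1H,3H-furo[3,4-c]furan-1-one | O=C1O[C@@H](c2cc(OCc3ccccc3)c(OCc3ccccc3)c(OCc3ccccc3)c2)C2=CO[C@H](c3ccc(OCc4ccccc4)c(OCc4ccccc4)c3)[C@@H]12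
F11 | step 5 | (3R,3aR,6S,6aS)-6-[3,4-bis(benzyloxy)phenyl]-3-[3,4,5-tris(benzyloxy)phenyl]tetrahydro-1H,3H-furo[3,4-c]furan-1-one | O=C1O[C@@H](c2cc(OCc3ccccc3)c(OCc3ccccc3)c(OCc3ccccc3)c2)[C@H]2CO[C@H](c3ccc(OCc4ccccc4)c(OCc4ccccc4)c3)[C@@H]12
F12 | step 5 | (2S,3S,4R)-2-[3,4-bis(benzyloxy)phenyl]-4-{(R)-hydroxy[3,4,5-tris(benzyloxy)phenyl]methyl}oxolane-3-carboxylic acid | O[C@@H](c1cc(OCc2ccccc2)c(OCc2ccccc2)c(OCc2ccccc2)c1)[C@H]1CO[C@H](c2ccc(OCc3ccccc3)c(OCc3ccccc3)c2)[C@H]1C(=O)O
F0 | step 9 | none | none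
F13 | step 2 | rac-(2E)-3-[3,4-bis(benzyloxy)phenyl]-2-({[tert-butyl(dimethyl)silyl]oxy}methyl)-1-[3,4,5-tris(benzyloxy)phenyl]prop-2-en-1-yl diethylborinate | CCB(CC)OC(c1cc(OCc2ccccc2)c(OCc2ccccc2)c(OCc2ccccc2)c1)/C(CO[Si](C)(C)C(C)(C)C)=C/c1ccc(OCc2ccccc2)c(OCc2ccccc2)c1
F14 | step 2 | rac-(2E)-3-[3,4-bis(benzyloxy)phenyl]-2-({[tert-butyl(dimethyl)silyl]oxy}methyl)-1-[3,4,5-tris(benzyloxy)phenyl]prop-2-en-1-ol | OC(c1cc(OCc2ccccc2)c(OCc2ccccc2)c(OCc2ccccc2)c1)/C(CO[Si](C)(C)C(C)(C)C)=C/c1ccc(OCc2ccccc2)c(OCc2ccccc2)c1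
F15 | step 2 | (S)-[(2S,3S)-3-[3,4-bis(benzyloxy)phenyl]-2-({[tert-butyl(dimethyl)silyl]oxy}methyl)oxiran-2-yl][3,4,5-tris(benzyloxy)phenyl]methanol | O[C@@H](c1cc(OCc2ccccc2)c(OCc2ccccc2)c(OCc2ccccc2)c1)[C@]1(CO[Si](C)(C)C(C)(C)C)O[C@H]1c1ccc(OCc2ccccc2)c(OCc2ccccc2)c1
F0 | step 10 | none | none
A1 | alternative 1 | tert-butyl 6-[3,4-bis(benzyloxy)phenyl]-1-oxo-3-[3,4,5-tris(benzyloxy)phenyl]tetrahydro-1H,3H-furo[3,4-c]furan-6a-carboxylate (C3, C3a and C6 as in 17, ester in the place of H6a) | O=C1O[C@H](c2cc(OCc3ccccc3)c(OCc3ccccc3)c(OCc3ccccc3)c2)[C@H]2CO[C@H](c3ccc(OCc4ccccc4)c(OCc4ccccc4)c3)[C@@]12C(=O)OC(C)(C)C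
A2 | alternative 1 | di-tert-butyl 2-[(S)-[3,4-bis(benzyloxy)phenyl]({(2E)-3-[3,4,5-tris(benzyloxy)phenyl]prop-2-en-1-yl}oxy)methyl]propanedioate | CC(C)(C)OC(=O)C(C(=O)OC(C)(C)C)[C@H](OC/C=C/c1cc(OCc2ccccc2)c(OCc2ccccc2)c(OCc2ccccc2)c1)c1ccc(OCc2ccccc2)c(OCc2ccccc2)c1
A3 | alternative 2 | 2-[3,4-bis(benzyloxy)phenyl]-4-{1-[3,4,5-tris(benzyloxy)phenyl]ethenyl}oxolane-3-carboxylic acid (2,3-trans, 3,4-cis; ring carbons as C6, C6a and C3a of 17) | C=C(c1cc(OCc2ccccc2)c(OCc2ccccc2)c(OCc2ccccc2)c1)[C@H]1CO[C@H](c2ccc(OCc3ccccc3)c(OCc3ccccc3)c2)[C@H]1C(=O)O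
A4 | alternative 2 | (4S,7Z)-4-[3,4-bis(benzyloxy)phenyl]-8-[3,4,5-tris(benzyloxy)phenyl]-3,4,6,9-tetrahydro-2H-1,5-dioxonin-2-one | O=C1OC/C(c2cc(OCc3ccccc3)c(OCc3ccccc3)c(OCc3ccccc3)c2)=C\CO[C@H](c2ccc(OCc3ccccc3)c(OCc3ccccc3)c2)C1
A5 | alternative 3 | (3S,3aR,6S,6aS)-6-[3,4-bis(benzyloxy)phenyl]-3-[3,4,5-tris(benzyloxy)phenyl]tetrahydro-1H,3H-furo[3,4-c]furan-1-one | O=C1O[C@H](c2cc(OCc3ccccc3)c(OCc3ccccc3)c(OCc3ccccc3)c2)[C@H]2CO[C@H](c3ccc(OCc4ccccc4)c(OCc4ccccc4)c3)[C@@H]12
A6 | alternative 3 | (5S)-5-[3,4,5-tris(benzyloxy)phenyl]furan-2(5H)-one | O=C1O[C@H](c2cc(OCc3ccccc3)c(OCc3ccccc3)c(OCc3ccccc3)c2)C=C1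
A7 | alternative 3 | ({[3,4-bis(benzyloxy)phenyl](chloro)methoxy}methyl)trimethylsilane | C[Si](C)(C)COC(Cl)c1ccc(OCc2ccccc2)c(OCc2ccccc2)c1
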